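How strongly does the rate at 20% conversion in the flask answer to its catalyst charge and to its reagent charge?

the same everywhere: substrate 0.050 M; added ligand 0.11 mM

| charge | reagent | free catalyst | remark |
|---|---|---|---|
| theta | 0.075 M | 25 µM | run made earlier |
| beta | 0.075 M | 38 µM | run made earlier |
| flask | 0.0750 M | 50 µM |  |

- theta (time / h: product / %, substrate / %): 2.50: 5.1, 95.2; 5.00: 9.3, 90.9; 6.00: 10.6, 89.3; 10.0: 16.2, 83.4; 12.0: 19.3, 81.1; 15.0: 22.6, 77.4
- beta (time / h: product / %, substrate / %): 1.33: 3.5, 96.0; 2.00: 6.1, 93.9; 3.00: 8.8, 91.7; 5.00: 13.5, 87.1; 6.00: 15.2, 84.4; 10.0: 23.1, 77.3; 15.0: 31.0, 69.2

(readings scatter by 0.3 percentage points)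

- apparent order in free catalyst when 20% of the substrate are converted (percent change of the rate of making product for one percent more free catalyst charged)
- apparent order in reagent when 20% of the substrate are converted (percent change of the rate of making product for one percent more reagent charged)

- no earlier run changes the charge of reagent; that part of a forecast is a guess

I take the given numbers in turn. The charges of substrate, reagent and added ligand are equal in theta, beta and the flask, so an error shared by all three in any of them drops out when I carry one run over to another; for the same reason, comparing these runs shows no effect of the reagent charge. The catalyst charge differs, and if the rate follows it, an error in that charge passes one for one into any time I carry over, so this number has to be known well. The scatter of 0.3 percentage points sits on a gain of 3.3 points between the two theta readings I use.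

So I keep one quantity, the catalyst-time to 20%: the catalyst charge multiplied by the hours until product reaches that level. Interpolated, the theta run crosses at 12.6 h, which gives 1.14 M·s. With that catalyst-time, the beta run should be there at 8.31 h, and its readings, interpolated, show 19.8% then. I therefore read an order near one in catalyst and expect the flask to arrive at 6.32 h. For reagent I have no reckoning.

The forecast gives 0.95 for catalyst and 0.8 for reagent, saying of the fall in rate: “That suggests first order in reagent, although product inhibition could mimic it.”

The flask gives 1.0 for catalyst and 0.33 for reagent.

    substrate + free catalyst → catalyst intermediate A (k = 0.900 L mol⁻¹ s⁻¹)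
    reagent + catalyst intermediate A → catalyst intermediate B (k = 0.370 L mol⁻¹ s⁻¹)
    catalyst intermediate B ⇌ by-product + catalyst intermediate C (K = 0.0560 M, k = 0.0440 s⁻¹)
    catalyst intermediate C → free catalyst + product (k = 1.10 s⁻¹)
    free catalyst + added ligand ⇌ idle complex A (K = 2400 L mol⁻¹, k = 0.450 L mol⁻¹ s⁻¹)
    free catalyst + by-product ⇌ idle complex B, settled at all times (K = 160 L mol⁻¹)

The flask reaches 20% at 6.25 h, a catalyst-time of 1.13 M·s against 1.14 M·s from theta. Its reagent order lies below the forecast by a factor of 2.42, and one part of the reason can be shown. At that conversion, idle complex B, an off-cycle form made from free catalyst and by-product, holds 30.6% of the catalyst. In a run of this flask without that binding, the rate is 1.45 times the actual one, and the reagent order rises from 0.33 to 0.49.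

(The data stem from a simulated flask for substances that don't exist; noise was put on by code.)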